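**Retrosynthetic overview**
1. The target comes from a bridged (Z)-enoate lactone by DIBAL-H reduction and MnO2 oxidation. The C16 chain is attached by a B-alkyl Suzuki coupling of a C1 vinyl group with a (1E,3Z,5E)-tetraenyl iodide, itself built from two carboaluminations and (Z)-1,2-dichloroethene.
2. The Z-tetrasubstituted alkene is set inside a temporary seven-membered lactone. That ring is closed by a new intramolecular Cu-catalysed nitronate alkylation followed by loss of HNO2.
3. The C1 quaternary centre and the C6 tertiary carbinol come from the key semipinacol 1,2-vinyl shift of a tetrasubstituted 2,3-epoxy alcohol.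
4. The epoxy alcohol comes from vinylzinc addition and directed epoxidation of a cyclohexenecarbaldehyde. That aldehyde comes from an organocatalytic nitro-Michael/aldol condensation, which sets C2.
5. Ring order: cyclohexene (step 3), then oxirane (step 4, consumed in step 5), then bridging lactone (step 7, opened in step 14).

Assumption: ring C3 (nitro-bearing) and the CHBr carbon are carried as epimer mixtures because both become sp2 in step 7, so their SMILES carry no descriptor; ring numbering is C1 = quaternary carbon, C2 = CH with the three-carbon arm, C3 = alkylidene carbon, C6 = tertiary carbinol carbon.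

**Step 1**
Reactants: 1 nitromethane; 2 methyl vinyl ketone
Product: 3 5-nitropentan-2-one
Conditions: 1 (10 equiv), KF/Al2O3 (cat.), neat, 0 °C → rt
Reagents that add atoms: none
Why: Base-catalysed Michael addition of nitromethane, in which the large excess of 1 suppresses double addition.

**Step 2**
Reactants: 4 methyl pent-4-enoate; 5 (E)-crotonaldehyde
Product: 6 methyl (E)-6-oxohex-4-enoate
Conditions: 5 (4 equiv), Hoveyda–Grubbs II (1.5 mol %), CH2Cl2, 40 °C
Reagents that add atoms: none
Why: Olefin cross-metathesis of a terminal alkene with an enal partner gives the E-enal selectively, and the ester is inert.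

**Step 3**
Reactants: 3 5-nitropentan-2-one; 6 methyl (E)-6-oxohex-4-enoate
Product: 8 methyl 3-[(1S)-2-formyl-3-methyl-6-nitrocyclohex-2-en-1-yl]propanoate, via Michael adduct 7 (not isolated)
Conditions: (R)-α,α-diphenylprolinol TMS ether (15 mol %), PhCO2H (20 mol %), MeOH, rt → 40 °C
Reagents that add atoms: none
Why: Iminium/enamine organocascade (nitro-Michael addition, then intramolecular aldol condensation) in which the (R)-catalyst shields one face of the E-iminium ion so that the nitronate carbon bonds to the enal β-carbon and sets C2, after which the enamine closes on the methyl ketone and dehydrates to the tetrasubstituted enal.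

**Step 4**
Reactants: 8 cyclohexenecarbaldehyde; 9 vinylmagnesium bromide
Product: 11 methyl 3-{(1S,2R,6S)-1-[(1R)-1-hydroxyprop-2-enyl]-6-methyl-3-nitro-7-oxabicyclo[4.1.0]heptan-2-yl}propanoate, via bis-allylic alcohol 10 (not isolated)
Conditions: ZnCl2, 9 (2 equiv per Zn), Et2O/dioxane, filter; 8, (+)-MIB (10 mol %), toluene, −10 °C; then t-BuOOH (decane), Ti(Oi-Pr)4 (20 mol %), 0 °C
Reagents that add atoms: tert-butyl hydroperoxide CC(C)(C)OO
Why: Amino-alcohol-catalysed vinylzinc 1,2-addition and titanium-directed epoxidation of the zinc alkoxide in one pot, in which (+)-MIB sends vinyl to the Re face (also the face anti to the pseudoaxial C2 arm) to give the (R)-carbinol, A(1,3) strain with the C6 methyl holds the carbinol C–H in the alkene plane so that oxygen arrives from the carbinol-O face (syn to the C2 arm), and the tetrasubstituted alkene reacts far faster than the vinyl group.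

**Step 5 (key step)**
Reactants: 11 epoxy alcohol
Product: 13 methyl 3-[(1S,2S,3S)-2-ethenyl-3-hydroxy-2-(hydroxymethyl)-3-methyl-6-nitrocyclohexyl]propanoate, via β-hydroxy aldehyde 12 (not isolated)
Conditions: ZnBr2 (20 mol %), CH2Cl2, 0 °C → rt; then MeOH, NaBH4, −20 °C
Reagents that add atoms: none
Why: Semipinacol rearrangement of a 2,3-epoxy alcohol in which Zn chelates the carbinol and oxirane oxygens and the vinyl group antiperiplanar to the C1–O bond shifts from the carbinol carbon to C1 with inversion, so that vinyl ends anti and CHO syn to the C6–OH (which keeps the oxirane configuration), vinyl out-competes hydride, and immediate NaBH4 reduction forestalls retro-aldol cleavage.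

**Step 6**
Reactants: 13 diol; 14 2-bromopropanoyl bromide
Product: 15 methyl 3-[(1S,2S,3S)-2-{[(2-bromopropanoyl)oxy]methyl}-2-ethenyl-3-hydroxy-3-methyl-6-nitrocyclohexyl]propanoate
Conditions: 14 (1.1 equiv), pyridine, CH2Cl2, −30 → 0 °C
Reagents that add atoms: none
Why: Chemoselective O-acylation of the only primary alcohol, since the tertiary C6–OH does not react with the acid bromide at low temperature.

**Step 7**
Reactants: 15 bromo ester
Product: 17 methyl 3-[(1S,5Z,9S,10R)-1-ethenyl-9-hydroxy-5,9-dimethyl-4-oxo-3-oxabicyclo[4.3.1]dec-5-en-10-yl]propanoate, via nitro lactone 16 (not isolated)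
Conditions: KOt-Bu (1.05 equiv), THF, −40 °C; CuBr (20 mol %), β-diketimine ligand (25 mol %), dioxane, 0.005 M, 40 °C; then DBU (2 equiv), rt
Reagents that add atoms: none
Why: Proposed new method: intramolecular copper-catalysed C-alkylation of a secondary nitronate by a tethered secondary α-bromo ester, followed in the same flask by E1cB loss of HNO2 – the Cu(I) nitronate abstracts bromine, the α-acyl radical recombines at the nitronate carbon that sits 1,3-diaxial to the C1 CH2O arm (forming the C3–Cα bond and the seven-membered ring, while O-alkylation would need a nine-membered ring), and DBU then expels nitrite so that the tetrasubstituted alkene can only be Z because the carbonyl carbon and C2 share the seven-membered ring (the alkene is trans only in the nine-membered ring, so bridgehead strain is tolerable); the closest known reaction types are the intermolecular Cu-catalysed alkylation of nitroalkanes with α-bromo carbonyl compounds and the base-induced HNO2 elimination of β-nitro esters.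

**Step 8**
Reactants: 18 5-bromo-2-methylpent-2-ene; 19 lithium acetylide–ethylenediamine complex
Product: 20 6-methylhept-5-en-1-yne
Conditions: DMSO, 10 °C → rt
Reagents that add atoms: none
Why: SN2 alkylation of acetylide with a primary homoallylic bromide.

**Step 9**
Reactants: 21 (Z)-1,2-dichloroethene; 22 ethynyltrimethylsilane
Product: 23 [(Z)-4-chlorobut-3-en-1-ynyl]trimethylsilane
Conditions: 21 (4 equiv), Pd(PPh3)4 (3 mol %), CuI (6 mol %), n-BuNH2, Et2O, rt
Reagents that add atoms: none
Why: Sonogashira mono-coupling of excess (Z)-dichloroethene proceeds with retention, so the future central Z-alkene is taken from the starting material.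

**Step 10**
Reactants: 20 enyne; 23 (Z)-chloroenyne
Product: 25 trimethyl[(3Z,5E)-6,10-dimethylundeca-3,5,9-trien-1-ynyl]silane, via alkenylalane 24 (not isolated)
Conditions: Me3Al (2 equiv), Cp2ZrCl2 (20 mol %), CH2Cl2, rt; then 23, Pd(Pt-Bu3)2 (3 mol %), ZnCl2 (20 mol %), THF, rt
Reagents that add atoms: trimethylaluminium C[Al](C)C
Why: Negishi Zr-catalysed syn-carboalumination sets the E-trisubstituted alkene, and the Pd/Zn-catalysed Negishi coupling with the activated alkenyl chloride retains both alkene geometries.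

**Step 11**
Reactants: 25 silyl dienyne
Product: 26 (3Z,5E)-6,10-dimethylundeca-3,5,9-trien-1-yne
Conditions: K2CO3 (20 mol %), MeOH, rt
Reagents that add atoms: none
Why: Mild methanolytic C-desilylation of an alkynylsilane leaves the Z-diene untouched.

**Step 12**
Reactants: 26 dienyne
Product: 28 (1E,3Z,5E)-1-iodo-2,6,10-trimethylundeca-1,3,5,9-tetraene, via alkenylalane 27 (not isolated)
Conditions: Me3Al (2 equiv), Cp2ZrCl2 (25 mol %), CH2Cl2, 0 °C → rt; then I2 (1.0 equiv), THF, −40 °C, dark
Reagents that add atoms: trimethylaluminium C[Al](C)C; iodine II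
Why: A second Negishi carboalumination of the conjugated terminal alkyne followed by iodinolysis with retention gives the E-iodoalkene, and cold, dark, stoichiometric iodine avoids Z→E isomerisation.

**Step 13**
Reactants: 17 vinyl lactone; 28 tetraenyl iodide
Product: 30 methyl 3-{(1S,5Z,9S,10R)-9-hydroxy-5,9-dimethyl-4-oxo-1-[(3E,5Z,7E)-4,8,12-trimethyltrideca-3,5,7,11-tetraenyl]-3-oxabicyclo[4.3.1]dec-5-en-10-yl}propanoate, via B-alkyl-9-BBN adduct 29 (not isolated)
Conditions: 9-BBN-H (2.5 equiv), THF, rt; then aq Cs2CO3 (destroys excess borane), 28, Pd(dppf)Cl2 (5 mol %), AsPh3 (5 mol %), DMF, rt, dark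
Reagents that add atoms: none
Why: Anti-Markovnikov hydroboration of the only reactive alkene (the tetrasubstituted enoate and both esters are inert to 9-BBN) followed by B-alkyl Suzuki–Miyaura coupling, which retains the iodide geometry.

**Step 14**
Reactants: 30 lactone ester
Product: 31 (2Z)-2-{(2R,3S,4S)-4-hydroxy-3-(hydroxymethyl)-2-(3-hydroxypropyl)-4-methyl-3-[(3E,5Z,7E)-4,8,12-trimethyltrideca-3,5,7,11-tetraenyl]cyclohexylidene}propan-1-ol
Conditions: DIBAL-H (8 equiv), CH2Cl2, −78 → −20 °C; Rochelle salt
Reagents that add atoms: none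
Why: Exhaustive 1,2-reduction opens the lactone to the C1 CH2OH and the Z-allylic alcohol and turns the methyl ester into the hydroxypropyl arm, without touching alkenes or stereocentres.

**Step 15**
Reactants: 31 tetraol
Product: 32 target CNP0179699.1
Conditions: MnO2 (25 equiv), CH2Cl2, rt, dark
Reagents that add atoms: none
Why: MnO2 oxidises only the allylic alcohol to the enal with retention of the Z geometry, while the saturated primary and tertiary alcohols are untouched.

**Compound list**
1 | nitromethane | C[N+](=O)[O-] | starting material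
2 | methyl vinyl ketone | CC(=O)C=C | starting material
3 | 5-nitropentan-2-one | CC(=O)CCC[N+](=O)[O-] | intermediate
4 | methyl pent-4-enoate | COC(=O)CCC=C | starting material
5 | (E)-crotonaldehyde | C/C=C/C=O | starting material
6 | methyl (E)-6-oxohex-4-enoate | COC(=O)CC/C=C/C=O | intermediate
7 | methyl (4S)-5-nitro-8-oxo-4-(2-oxoethyl)nonanoate | COC(=O)CC[C@@H](CC=O)C([N+](=O)[O-])CCC(C)=O | intermediate (not isolated)
8 | methyl 3-[(1S)-2-formyl-3-methyl-6-nitrocyclohex-2-en-1-yl]propanoate | O=CC1=C(C)CCC([N+](=O)[O-])[C@H]1CCC(=O)OC | intermediate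
9 | vinylmagnesium bromide | C=C[Mg]Br | starting material
10 | methyl 3-{(1S)-2-[(1R)-1-hydroxyprop-2-enyl]-3-methyl-6-nitrocyclohex-2-en-1-yl}propanoate (formed as zinc alkoxide) | C=C[C@@H](O)C1=C(C)CCC([N+](=O)[O-])[C@H]1CCC(=O)OC | intermediate (not isolated)
11 | methyl 3-{(1S,2R,6S)-1-[(1R)-1-hydroxyprop-2-enyl]-6-methyl-3-nitro-7-oxabicyclo[4.1.0]heptan-2-yl}propanoate | C=C[C@@H](O)[C@]12O[C@@]1(C)CCC([N+](=O)[O-])[C@H]2CCC(=O)OC | intermediate
12 | methyl 3-[(1S,2R,3S)-2-ethenyl-2-formyl-3-hydroxy-3-methyl-6-nitrocyclohexyl]propanoate | C=C[C@@]1(C=O)[C@H](CCC(=O)OC)C([N+](=O)[O-])CC[C@]1(C)O | intermediate (not isolated)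
13 | methyl 3-[(1S,2S,3S)-2-ethenyl-3-hydroxy-2-(hydroxymethyl)-3-methyl-6-nitrocyclohexyl]propanoate | C=C[C@@]1(CO)[C@H](CCC(=O)OC)C([N+](=O)[O-])CC[C@]1(C)O | intermediate
14 | 2-bromopropanoyl bromide | CC(Br)C(=O)Br | starting material
15 | methyl 3-[(1S,2S,3S)-2-{[(2-bromopropanoyl)oxy]methyl}-2-ethenyl-3-hydroxy-3-methyl-6-nitrocyclohexyl]propanoate | C=C[C@@]1(COC(=O)C(C)Br)[C@H](CCC(=O)OC)C([N+](=O)[O-])CC[C@]1(C)O | intermediate
16 | methyl 3-[(1S,9S,10S)-1-ethenyl-9-hydroxy-5,9-dimethyl-6-nitro-4-oxo-3-oxabicyclo[4.3.1]decan-10-yl]propanoate | C=C[C@]12COC(=O)C(C)C([N+](=O)[O-])(CC[C@]1(C)O)[C@H]2CCC(=O)OC | intermediate (not isolated)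
17 | methyl 3-[(1S,5Z,9S,10R)-1-ethenyl-9-hydroxy-5,9-dimethyl-4-oxo-3-oxabicyclo[4.3.1]dec-5-en-10-yl]propanoate | C=C[C@]12COC(=O)/C(C)=C(/CC[C@]1(C)O)[C@H]2CCC(=O)OC | intermediate
18 | 5-bromo-2-methylpent-2-ene | CC(C)=CCCBr | starting material
19 | lithium acetylide–ethylenediamine complex | [Li]C#C.NCCN | starting material
20 | 6-methylhept-5-en-1-yne | CC(C)=CCCC#C | intermediate
21 | (Z)-1,2-dichloroethene | Cl/C=C\Cl | starting material
22 | ethynyltrimethylsilane | C#C[Si](C)(C)C | starting material
23 | [(Z)-4-chlorobut-3-en-1-ynyl]trimethylsilane | C[Si](C)(C)C#C/C=C\Cl | intermediate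
24 | [(E)-2,6-dimethylhepta-1,5-dienyl]dimethylalane | CC(C)=CCC/C(C)=C/[Al](C)C | intermediate (not isolated)
25 | trimethyl[(3Z,5E)-6,10-dimethylundeca-3,5,9-trien-1-ynyl]silane | CC(C)=CCC/C(C)=C/C=C\C#C[Si](C)(C)C | intermediate
26 | (3Z,5E)-6,10-dimethylundeca-3,5,9-trien-1-yne | CC(C)=CCC/C(C)=C/C=C\C#C | intermediate
27 | dimethyl[(1E,3Z,5E)-2,6,10-trimethylundeca-1,3,5,9-tetraenyl]alane | CC(C)=CCC/C(C)=C/C=C\C(C)=C\[Al](C)C | intermediate (not isolated)
28 | (1E,3Z,5E)-1-iodo-2,6,10-trimethylundeca-1,3,5,9-tetraene | CC(C)=CCC/C(C)=C/C=C\C(C)=C\I | intermediate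
29 | B-alkyl-9-BBN adduct of 17 (C1 arm = CH2CH2–9-BBN) | C3CCC4CCCC3B4CC[C@]12COC(=O)/C(C)=C(/CC[C@]1(C)O)[C@H]2CCC(=O)OC | intermediate (not isolated)
30 | methyl 3-{(1S,5Z,9S,10R)-9-hydroxy-5,9-dimethyl-4-oxo-1-[(3E,5Z,7E)-4,8,12-trimethyltrideca-3,5,7,11-tetraenyl]-3-oxabicyclo[4.3.1]dec-5-en-10-yl}propanoate | CC(C)=CCC/C(C)=C/C=C\C(C)=C\CC[C@]12COC(=O)/C(C)=C(/CC[C@]1(C)O)[C@H]2CCC(=O)OC | intermediate
31 | (2Z)-2-{(2R,3S,4S)-4-hydroxy-3-(hydroxymethyl)-2-(3-hydroxypropyl)-4-methyl-3-[(3E,5Z,7E)-4,8,12-trimethyltrideca-3,5,7,11-tetraenyl]cyclohexylidene}propan-1-ol | CC(C)=CCC/C(C)=C/C=C\C(C)=C\CC[C@@]1(CO)[C@H](CCCO)/C(=C(/C)CO)CC[C@]1(C)O | intermediate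
32 | (2Z)-2-{(2R,3S,4S)-4-hydroxy-3-(hydroxymethyl)-2-(3-hydroxypropyl)-4-methyl-3-[(3E,5Z,7E)-4,8,12-trimethyltrideca-3,5,7,11-tetraenyl]cyclohexylidene}propanal | CC(C)=CCC/C(C)=C/C=C\C(C)=C\CC[C@@]1(CO)[C@H](CCCO)/C(=C(/C)C=O)CC[C@]1(C)O | target

**Step count**
- Total: 15 steps.
- Longest linear sequence: 9 steps (1, 3, 4, 5, 6, 7, 13, 14, 15).

**Three steps most likely to fail**

**Step 4.**
- Risks: the acidic nitro C–H may consume zinc reagent. The tetrasubstituted enal is hindered. The epoxidation must occur syn to the C2 arm, against the steric bias.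
- Fallback: sets out from 8 and returns at 11. The oxirane face is set first, by reagent control, and the vinyl group is added afterwards.
- Luche reduction of 8 (NaBH4, CeCl3) gives the primary allylic alcohol F1.
- Sharpless asymmetric epoxidation with L-(+)-diethyl tartrate, Ti(Oi-Pr)4 and t-BuOOH gives the epoxy alcohol F2.
- Parikh–Doering oxidation gives the epoxy aldehyde F3.
- Chelation-controlled addition of divinylzinc then gives 11. Zinc bridges the aldehyde and oxirane oxygens, and attack comes from the side away from the C6 methyl.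

**Step 5.**
- Risks: C6 is also fully substituted, so the Lewis acid may ionise the C6–O bond instead. That would lead to allylic alcohols or ring-contracted ketones. The aldol-type product may also cleave by retro-aldol reaction.

**Step 7 (the proposed new step).**
- Risks: the α-acyl radical may add to the C1 vinyl group. The nitronate may be O-alkylated. The seven-membered ring may not close.
- Fallback with known chemistry: sets out from 13 and returns at 17.
- A buffered reductive Nef reaction (NaOMe, then TiCl3/NH4OAc) gives the keto diol F4.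
- Acylation with 14 and pyridine gives the bromo ester ketone F5.
- A SmI2-mediated intramolecular Reformatsky reaction (THF, −78 °C, high dilution) closes the β-hydroxy lactone F6.
- Dehydration with SOCl2/pyridine gives 17, where the ring again allows only the Z-alkene.

**Further compounds**
F1 | step 4 | methyl 3-[(1S)-2-(hydroxymethyl)-3-methyl-6-nitrocyclohex-2-en-1-yl]propanoate | OCC1=C(C)CCC([N+](=O)[O-])[C@H]1CCC(=O)OC
F2 | step 4 | methyl 3-[(1S,2R,6S)-1-(hydroxymethyl)-6-methyl-3-nitro-7-oxabicyclo[4.1.0]heptan-2-yl]propanoate | OC[C@]12O[C@@]1(C)CCC([N+](=O)[O-])[C@H]2CCC(=O)OC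
F3 | step 4 | methyl 3-[1-formyl-6-methyl-3-nitro-7-oxabicyclo[4.1.0]heptan-2-yl]propanoate (same spatial arrangement as F2) | O=C[C@]12O[C@@]1(C)CCC([N+](=O)[O-])[C@H]2CCC(=O)OC
F4 | step 7 | methyl 3-[2-ethenyl-3-hydroxy-2-(hydroxymethyl)-3-methyl-6-oxocyclohexyl]propanoate (configuration as in 13) | C=C[C@@]1(CO)[C@H](CCC(=O)OC)C(=O)CC[C@]1(C)O
F5 | step 7 | 2-bromopropanoate ester of F4 at the primary alcohol | C=C[C@@]1(COC(=O)C(C)Br)[C@H](CCC(=O)OC)C(=O)CC[C@]1(C)O
F6 | step 7 | methyl 3-[1-ethenyl-6,9-dihydroxy-5,9-dimethyl-4-oxo-3-oxabicyclo[4.3.1]decan-10-yl]propanoate | C=C[C@]12COC(=O)C(C)C(O)(CC[C@]1(C)O)[C@H]2CCC(=O)OC
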